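**Assumption:** Kanzonol C has no stereocentres, so "single enantiomer" does not apply; the only stereo-element is the (E)-enone, set in Step 4. The route is designed from known reaction types and has not been run.

## Retrosynthetic overview

1. Both C-prenyl groups come from aryl 1,1-dimethylallyl ("reverse-prenyl") ethers by a double aromatic Claisen rearrangement in the last step.
2. These ethers also serve as base-stable protection of the two 4-OH groups, so the enone is disconnected by Claisen–Schmidt condensation with no separate protecting-group steps.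
3. Each ether is made by Pd(0)-catalysed O-tert-prenylation of 2,4-dihydroxyacetophenone or 4-hydroxybenzaldehyde with a tertiary allylic carbonate.
4. The carbonate is made from 2-methylbut-3-en-2-ol and Boc2O.
5. No rings are formed; both benzene rings are bought.

## Route

**Step 1**
Reactants: 1 (2-methylbut-3-en-2-ol); 2 (di-tert-butyl dicarbonate)
Product: 3 (tert-butyl 2-methylbut-3-en-2-yl carbonate)
Conditions: n-BuLi (1.05 eq), THF, −78 → 0 °C; then Boc2O, 0 °C → rt
Reagents that add atoms: Boc2O, CC(C)(C)OC(=O)OC(=O)OC(C)(C)C
Why: Acylation of the lithium alkoxide of a tertiary alcohol with Boc2O gives the mixed carbonate cleanly; it is the π-allyl precursor for Steps 2 and 3.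

**Step 2**
Reactants: 4 (2,4-dihydroxyacetophenone); 3
Product: 5 (1-[2-hydroxy-4-(2-methylbut-3-en-2-yloxy)phenyl]ethanone)
Conditions: 3 (1.15 eq), Pd(PPh3)4 (2 mol %), THF, 4 Å MS, 0 °C, stop at full conversion
Reagents that add atoms: carbonate 3, C=CC(C)(C)OC(=O)OC(C)(C)C (delivers the C5 unit; CO2 and t-BuOH are lost)
Why: In this Tsuji–Trost O-allylation the phenoxide attacks the more substituted terminus of the 1,1-dimethyl-π-allyl-Pd under kinetic control, giving the tertiary ether; only the free 4-OH reacts because the 2-OH is hydrogen-bonded to the ketone.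

**Step 3**
Reactants: 6 (4-hydroxybenzaldehyde); 3
Product: 7 (4-(2-methylbut-3-en-2-yloxy)benzaldehyde)
Conditions: 3 (1.2 eq), Pd(PPh3)4 (2 mol %), THF, 4 Å MS, 0 °C, short reaction time
Reagents that add atoms: carbonate 3, C=CC(C)(C)OC(=O)OC(C)(C)C
Why: Same decarboxylative Tsuji–Trost O-tert-prenylation; low temperature and early quench prevent Pd-mediated isomerisation to the linear O-prenyl ether, and the aldehyde is inert.

**Step 4**
Reactants: 5; 7
Product: 8 ((E)-1-[2-hydroxy-4-(2-methylbut-3-en-2-yloxy)phenyl]-3-[4-(2-methylbut-3-en-2-yloxy)phenyl]prop-2-en-1-one)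
Conditions: KOH (50 % aq, 5 eq), EtOH, 0 °C → rt, 24–48 h; quench at 0 °C with aq NH4Cl/AcOH to pH ≈ 6
Reagents that add atoms: none (water is lost)
Why: Claisen–Schmidt aldol condensation; E1cB dehydration gives the thermodynamic (E)-enone, and the tertiary allyl aryl ethers survive base at rt (strong acid and heat are avoided in work-up).

**Step 5**
Reactants: 8
Product: 9 (Kanzonol C, (E)-1-[2,4-dihydroxy-3-(3-methylbut-2-enyl)phenyl]-3-[4-hydroxy-3-(3-methylbut-2-enyl)phenyl]prop-2-en-1-one)
Conditions: degassed o-xylene (0.02 M), Ar, 125–130 °C, 2–4 h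
Reagents that add atoms: none
Why: Double aromatic Claisen rearrangement converts each O–C(CH3)2–CH=CH2 into an ortho C–CH2–CH=C(CH3)2. The B-ring has two equivalent ortho positions; on the A-ring the chelated 2'-OH/C=O directs migration to C-3', as with 4-O-allylresacetophenones. Neutral, moderate-temperature conditions should leave the (E)-enone and the 2'-hydroxychalcone intact (no flavanone or chroman formation expected).

## Compound list

1 | 2-methylbut-3-en-2-ol | CC(C)(O)C=C | starting material
2 | di-tert-butyl dicarbonate (Boc2O) | CC(C)(C)OC(=O)OC(=O)OC(C)(C)C | starting material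
3 | tert-butyl 2-methylbut-3-en-2-yl carbonate | C=CC(C)(C)OC(=O)OC(C)(C)C | intermediate
4 | 2,4-dihydroxyacetophenone | CC(=O)c1ccc(O)cc1O | starting material
5 | 1-[2-hydroxy-4-(2-methylbut-3-en-2-yloxy)phenyl]ethanone | CC(=O)c1ccc(OC(C)(C)C=C)cc1O | intermediate
6 | 4-hydroxybenzaldehyde | O=Cc1ccc(O)cc1 | starting material
7 | 4-(2-methylbut-3-en-2-yloxy)benzaldehyde | O=Cc1ccc(OC(C)(C)C=C)cc1 | intermediate
8 | (E)-2'-hydroxy-4,4'-bis(2-methylbut-3-en-2-yloxy)chalcone | C=CC(C)(C)Oc1ccc(/C=C/C(=O)c2ccc(OC(C)(C)C=C)cc2O)cc1 | intermediate
9 | Kanzonol C | CC(C)=CCc1cc(/C=C/C(=O)c2ccc(O)c(CC=C(C)C)c2O)ccc1O | target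

## Summary

Total steps: 5.
Longest linear sequence: 4 (Step 1 → Step 2 or 3 → Step 4 → Step 5).

Steps most likely to fail, each with a fallback that changes the approach:

1. **Step 5 (double Claisen).** Risks are partial migration to C-5' on the A-ring and thermal chalcone-to-flavanone cyclisation. Fallback: rearrange at the monomer stage (5 → 2,4-dihydroxy-3-prenylacetophenone; 7 → 4-hydroxy-3-prenylbenzaldehyde), purify the regioisomers there, protect both 4-OH groups as MOM ethers, run the Claisen–Schmidt condensation, and remove MOM with mild acid.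
2. **Step 3 (and to a lesser extent Step 2).** The acidic, electron-poor phenol can re-ionise under Pd(0) and give the linear O-prenyl ether. Fallback: Cu-catalysed O-alkylation with 3-chloro-3-methylbut-1-yne (cat. CuCl2, DBU, MeCN, 0 °C) to the 1,1-dimethylpropargyl ether, then Lindlar semi-hydrogenation to the same 1,1-dimethylallyl ether.
3. **Step 4 (Claisen–Schmidt).** Risks are slow condensation, flavanone formation and ether loss on work-up. Fallback: a stepwise directed aldol, using the lithium dianion of 5 (LiHMDS, 2.2 eq, THF, −78 °C) added to 7, followed by a separate dehydration of the β-hydroxy ketone (MsCl/Et3N, then DBU) to the (E)-enone.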